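**Assumption:** the target SMILES describes the centrosymmetric α-truxillic-type cyclobutane (the two aryl groups trans, the two acyl groups trans, each acyl cis to one neighbouring aryl and trans to the other). This isomer is achiral (meso), so "single enantiomer" is read as this single diastereomer and no absolute stereocontrol is needed.

**Retrosynthetic overview**
1. Target 17 ⇒ diacid 13 + two molecules of 5,6-dihydropyridin-2(1H)-one 14 (twofold N-acylation; the lactam rings are bought ready-made).
2. Cyclobutane 12 ⇒ all-equatorial, centrosymmetric piperazine 10 by twofold stereoretentive nitrogen deletion (ring contraction six → five → four; each C–N–C bridge becomes a C–C bond).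
3. Piperazine 10 ⇒ two molecules of glycine imine 9 (head-to-tail double Mannich cyclodimerisation under thermodynamic control).
4. Imine 9 ⇒ 3,4,5-trimethoxybenzaldehyde 6 (from p-cresol 1) + glycine methyl ester.
5. Ring order: arene (present in 1) → piperazine → pyrrolidine (transient) → cyclobutane.

**Route**

Step 1
Reactants: 1 p-cresol
Product: 4 3,5-dibromo-4-hydroxybenzaldehyde, via dibromocresol 2 (not isolated), via benzal bromide 3 (not isolated)
Conditions: Br2 (2.05 equiv), o-dichlorobenzene, 35 °C; Br2 (2.1 equiv), 155 °C; H2O, 100 °C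
Reagents that add atoms: bromine, BrBr; water, O
Why: Electrophilic aromatic bromination at both positions ortho to OH (para is blocked), then free-radical benzylic dibromination at high temperature and hydrolysis of the gem-dibromide give the aldehyde; no stereocenter is formed.

Step 2
Reactants: 4 3,5-dibromo-4-hydroxybenzaldehyde
Product: 6 3,4,5-trimethoxybenzaldehyde, via sodium syringaldehyde phenolate 5 (not isolated)
Conditions: NaOMe (4 equiv), CuCl (5 mol %), DMF–MeOH, 110 °C; then Me2SO4 (2.5 equiv), 55 °C
Reagents that add atoms: sodium methoxide, C[O-].[Na+]; dimethyl sulfate, COS(=O)(=O)OC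
Why: Ullmann-type CuCl-catalysed methoxylation of the two aryl bromides (activated by the para formyl group) followed by Williamson O-methylation of the phenolate in the same pot; no stereocenter is formed.

Step 3
Reactants: 6 3,4,5-trimethoxybenzaldehyde (2 equiv); 7 glycine methyl ester hydrochloride (2 equiv)
Product: 10 dimethyl (2R,3S,5S,6R)-3,6-bis(3,4,5-trimethoxyphenyl)piperazine-2,5-dicarboxylate (meso, all four substituents equatorial), via glycine methyl ester 8 (not isolated), via glycine imine 9 (not isolated)
Conditions: LiOMe (1.0 equiv), 3 Å MS, MeOH, 23 °C, 3 h; then LiOMe (0.3 equiv), MeOH (1.5 M), N2, 60 °C, 48 h, slow cooling (product crystallises)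
Reagents that add atoms: none
Why: Proposed new method: head-to-tail [3+3] double Mannich cyclodimerisation of a glycine aldimine under thermodynamic control — LiOMe reversibly forms the N,O-chelated lithio azomethine ylide (2-azaallyl anion) of 9, whose ester-bearing carbon adds to the C=N carbon of a second molecule of 9, and slow reversible α-deprotonation of the resulting N-alkyl glycinate in MeOH at 60 °C then allows a 6-endo Mannich closure onto the remaining aldimine; because the kinetically favoured five-membered aminal dimer and all four C-stereocentres stay in retro-Mannich and enolate equilibrium, the system should drain into the most stable and least soluble dimer, the all-equatorial chair piperazine (each CO2Me trans to its neighbouring aryl, aryls trans, centrosymmetric), which sets all four stereocentres; the closest known reaction types are the lithium salt/amine-mediated Mannich addition of glycine aldimines to imines and the head-to-tail [3+3] dimerisation of N-substituted azomethine ylides to piperazines.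

Step 4
Reactants: 10 dimethyl (2R,3S,5S,6R)-3,6-bis(3,4,5-trimethoxyphenyl)piperazine-2,5-dicarboxylate
Product: 12 dimethyl (1α,2α,3β,4β)-2,4-bis(3,4,5-trimethoxyphenyl)cyclobutane-1,3-dicarboxylate, via pyrrolidine 11 (not isolated)
Conditions: 4-CF3C6H4C(O)N(OBn)OPiv (3.4 equiv), THF (degassed), 45 °C, 36 h
Reagents that add atoms: none
Why: Proposed new method: twofold nitrogen deletion of a piperazine (sequential six → five → four ring contraction) — each N–H attacks the anomeric amide nitrogen with loss of pivalate, the N-alkoxy-N-aminoamide rearranges to the benzyl ester and a cyclic 1,1-diazene, and N2 loss gives a singlet 1,5- and then 1,4-biradical whose benzylic and α-ester termini recombine faster than they rotate, so each C–N–C bridge is replaced by a C–C bond with retention and the chair relationships (CO2Me trans to aryl across the old C–C bonds, cis across the new ones) become the α-truxillate configuration; the closest known reaction types are the single nitrogen deletion of secondary amines with anomeric amides (piperidine → cyclopentane, pyrrolidine → cyclobutane) and the iodonitrene-mediated contraction of 2-ester-5-aryl pyrrolidines to cyclobutanes, neither shown on a piperazine nor twice in one ring.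

Step 5
Reactants: 12 dimethyl (1α,2α,3β,4β)-2,4-bis(3,4,5-trimethoxyphenyl)cyclobutane-1,3-dicarboxylate
Product: 13 (1α,2α,3β,4β)-2,4-bis(3,4,5-trimethoxyphenyl)cyclobutane-1,3-dicarboxylic acid
Conditions: LiOH·H2O (6 equiv), THF–MeOH–H2O (3:1:1), 50 °C; then 1 M HCl
Reagents that add atoms: lithium hydroxide, [Li+].[OH-]
Why: Saponification is faster than enolisation of the ring C–H, and the trans-1,3-dicarboxylate is in any case the electrostatically preferred arrangement, so the four stereocentres are carried through unchanged.

Step 6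
Reactants: 13 (1α,2α,3β,4β)-2,4-bis(3,4,5-trimethoxyphenyl)cyclobutane-1,3-dicarboxylic acid; 14 5,6-dihydropyridin-2(1H)-one (2.4 equiv)
Product: 17 Piplartine-dimer A, via bis(acid chloride) 15 (not isolated), via lithium lactamate 16 (not isolated)
Conditions: 13, (COCl)2 (3 equiv), DMF (cat.), CH2Cl2, 0 → 23 °C, then evaporation; 14, LiN(SiMe3)2 (2.3 equiv), THF, −78 °C; then 15 in THF added, −78 → −40 °C
Reagents that add atoms: none
Why: Acid chloride formation followed by N-acylation of the lithium lactamate (imide formation as used for piperlongumine-type amides) is fast at −78 °C, and ketene formation is disfavoured by cyclobutylidene strain and the absence of an amine base, so the ring stereocentres and the lactam C=C are untouched.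

**Compound list**
1 | p-cresol | Cc1ccc(O)cc1 | starting material
2 | 2,6-dibromo-4-methylphenol | Cc1cc(Br)c(O)c(Br)c1 | intermediate
3 | 2,6-dibromo-4-(dibromomethyl)phenol | BrC(Br)c1cc(Br)c(O)c(Br)c1 | intermediate
4 | 3,5-dibromo-4-hydroxybenzaldehyde | O=Cc1cc(Br)c(O)c(Br)c1 | intermediate
5 | sodium 4-formyl-2,6-dimethoxyphenolate | [Na+].[O-]c1c(OC)cc(C=O)cc1OC | intermediate
6 | 3,4,5-trimethoxybenzaldehyde | COc1cc(C=O)cc(OC)c1OC | intermediate
7 | glycine methyl ester hydrochloride | COC(=O)CN.Cl | starting material
8 | glycine methyl ester (free base) | COC(=O)CN | intermediate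
9 | methyl (E)-N-(3,4,5-trimethoxybenzylidene)glycinate | COC(=O)C/N=C/c1cc(OC)c(OC)c(OC)c1 | intermediate
10 | dimethyl (2R,3S,5S,6R)-3,6-bis(3,4,5-trimethoxyphenyl)piperazine-2,5-dicarboxylate (meso; each CO2Me trans to the adjacent aryl, aryls trans, esters trans) | COc1cc([C@H]2[C@H](C(=O)OC)N[C@H](c3cc(OC)c(OC)c(OC)c3)[C@@H](C(=O)OC)N2)cc(OC)c1OC | intermediate
11 | dimethyl rel-(2R,3S,4S,5S)-3,5-bis(3,4,5-trimethoxyphenyl)pyrrolidine-2,4-dicarboxylate (racemic; 2,3-trans, 3,4-cis, 4,5-trans, 2,5-cis) | COc1cc([C@H]2[C@H](C(=O)OC)[C@H](c3cc(OC)c(OC)c(OC)c3)[C@@H](C(=O)OC)N2)cc(OC)c1OC | intermediate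
12 | dimethyl (1α,2α,3β,4β)-2,4-bis(3,4,5-trimethoxyphenyl)cyclobutane-1,3-dicarboxylate (α-truxillate type, centrosymmetric) | COc1cc([C@H]2[C@H](C(=O)OC)[C@H](c3cc(OC)c(OC)c(OC)c3)[C@H]2C(=O)OC)cc(OC)c1OC | intermediate
13 | (1α,2α,3β,4β)-2,4-bis(3,4,5-trimethoxyphenyl)cyclobutane-1,3-dicarboxylic acid | COc1cc([C@H]2[C@H](C(=O)O)[C@H](c3cc(OC)c(OC)c(OC)c3)[C@H]2C(=O)O)cc(OC)c1OC | intermediate
14 | 5,6-dihydropyridin-2(1H)-one | O=C1C=CCCN1 | starting material
15 | (1α,2α,3β,4β)-2,4-bis(3,4,5-trimethoxyphenyl)cyclobutane-1,3-dicarbonyl dichloride | COc1cc([C@H]2[C@H](C(=O)Cl)[C@H](c3cc(OC)c(OC)c(OC)c3)[C@H]2C(=O)Cl)cc(OC)c1OC | intermediate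
16 | lithium salt of 5,6-dihydropyridin-2(1H)-one (N-lithio lactamate) | [Li+].O=C1C=CCC[N-]1 | intermediate
17 | Piplartine-dimer A, 1,1'-{[(1α,2α,3β,4β)-2,4-bis(3,4,5-trimethoxyphenyl)cyclobutane-1,3-diyl]dicarbonyl}bis(5,6-dihydropyridin-2(1H)-one) | COc1cc([C@H]2[C@H](C(=O)N3CCC=CC3=O)[C@H](c3cc(OC)c(OC)c(OC)c3)[C@H]2C(=O)N2CCC=CC2=O)cc(OC)c1OC | target

**Total step count:** 6. **Longest linear sequence:** 6 steps (1 → 17).

**Three steps most likely to fail**

Step 3 (proposed new step). The dimerisation may stop at the kinetic five-membered aminal dimer, give diastereomer mixtures that do not funnel to the all-equatorial isomer, or suffer 2-azaallyl prototropy. The fallback uses known chemistry, sets out from 6 and 9 and comes back at 12. Aldehyde 6 is condensed with monomethyl malonate (pyridine, piperidine, 90 °C, Knoevenagel–Doebner) to give methyl (E)-3,4,5-trimethoxycinnamate F1. Imine 9 (made separately with Et3N and MgSO4 in CH2Cl2) and F1 undergo the established AgOAc/Et3N-catalysed endo-selective azomethine ylide [3+2] cycloaddition to give the endo pyrrolidine diester F2 (2,5-cis, 2,3-trans, 3,4-trans, 4,5-cis). The known iodonitrene contraction (PhI(OH)OTs, ammonium carbamate, CF3CH2OH, 80 °C) converts F2 with retention into the γ-type cyclobutane diester F3 (esters cis to each other). F3 is equilibrated at one ester-bearing carbon with NaOMe in MeOH. The α:γ ratio at equilibrium is not known; the centrosymmetric, less soluble 12 is removed by crystallisation and the mother liquor recycled.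

Step 4 (proposed new step). The biradicals may cleave to two molecules of the cinnamate, lose stereochemistry at the stabilised radical centres, or the reaction may stall at pyrrolidine 11. The fallback uses the classical stepwise 1,1-diazene chemistry, sets out from 10 and comes back at 12. Piperazine 10 is N-nitrosated (t-BuONO, CH2Cl2) to the 1,4-dinitrosopiperazine diester F4. Reduction with Zn in AcOH gives the 1,4-diaminopiperazine diester F5. Oxidation of F5 with HgO (EtOH–CH2Cl2, 0 → 23 °C) generates the two cyclic 1,1-diazenes at low temperature, which lose N2 with retention to give 12. The intermediates are isolable, so the two contractions can be monitored and optimised separately.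

Step 6. Risks are epimerisation of the ring C–H via ketene or imide enolate, conjugate addition to the unsaturated lactam, and incomplete second acylation. The fallback builds the lactam rings after amide formation, sets out from 13 and comes back at 17. Diacid 13 is coupled with but-3-en-1-amine (EDC·HCl, HOBt, CH2Cl2) to give the bis(N-but-3-enyl) amide F6. Deprotonation with LiN(SiMe3)2 at −78 °C and N-acylation with acryloyl chloride gives the bis(N-acryloyl-N-but-3-enyl) imide F7. Twofold ring-closing metathesis with the second-generation Grubbs catalyst RuCl2(=CHPh)(PCy3)(H2IMes) (CH2Cl2, 40 °C) closes both 5,6-dihydropyridin-2(1H)-one rings and gives 17.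

**Further compounds**
F1 | step 3 | methyl (E)-3-(3,4,5-trimethoxyphenyl)acrylate | COC(=O)/C=C/c1cc(OC)c(OC)c(OC)c1
F2 | step 3 | dimethyl rel-(2R,3S,4R,5S)-3,5-bis(3,4,5-trimethoxyphenyl)pyrrolidine-2,4-dicarboxylate (endo adduct, racemic) | COc1cc([C@H]2[C@@H](C(=O)OC)[C@H](c3cc(OC)c(OC)c(OC)c3)[C@@H](C(=O)OC)N2)cc(OC)c1OC
F3 | step 3 | dimethyl (1α,2α,3α,4β)-2,4-bis(3,4,5-trimethoxyphenyl)cyclobutane-1,3-dicarboxylate (γ-truxillate type) | COc1cc([C@H]2[C@@H](C(=O)OC)[C@H](c3cc(OC)c(OC)c(OC)c3)[C@H]2C(=O)OC)cc(OC)c1OC
F4 | step 4 | dimethyl (2R,3S,5S,6R)-1,4-dinitroso-3,6-bis(3,4,5-trimethoxyphenyl)piperazine-2,5-dicarboxylate | COc1cc([C@H]2[C@H](C(=O)OC)N(N=O)[C@H](c3cc(OC)c(OC)c(OC)c3)[C@@H](C(=O)OC)N2N=O)cc(OC)c1OC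
F5 | step 4 | dimethyl (2R,3S,5S,6R)-1,4-diamino-3,6-bis(3,4,5-trimethoxyphenyl)piperazine-2,5-dicarboxylate | COc1cc([C@H]2[C@H](C(=O)OC)N(N)[C@H](c3cc(OC)c(OC)c(OC)c3)[C@@H](C(=O)OC)N2N)cc(OC)c1OC
F6 | step 6 | (1α,2α,3β,4β)-N,N'-di(but-3-en-1-yl)-2,4-bis(3,4,5-trimethoxyphenyl)cyclobutane-1,3-dicarboxamide | COc1cc([C@H]2[C@H](C(=O)NCCC=C)[C@H](c3cc(OC)c(OC)c(OC)c3)[C@H]2C(=O)NCCC=C)cc(OC)c1OC
F7 | step 6 | (1α,2α,3β,4β)-N,N'-diacryloyl-N,N'-di(but-3-en-1-yl)-2,4-bis(3,4,5-trimethoxyphenyl)cyclobutane-1,3-dicarboxamide | COc1cc([C@H]2[C@H](C(=O)N(CCC=C)C(=O)C=C)[C@H](c3cc(OC)c(OC)c(OC)c3)[C@H]2C(=O)N(CCC=C)C(=O)C=C)cc(OC)c1OC
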